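**Remarks**

- Locants: the dihydrobenzodioxine is numbered O1, C2 (aryl-bearing), C3 (CH2O-bearing), O4, with the side chain on C7 (para to O4, meta to O1). The open chain of the key precursor is numbered from the carboxyl carbon C1 to the aryl-bearing C9.
- Abbreviations: ArM = 3,5-dimethoxy-4-(methoxymethoxy)phenyl; BD = the (2R,3R)-3-{[(tert-butyldimethylsilyl)oxy]methyl}-2-ArM-2,3-dihydro-1,4-benzodioxin-7-yl group.
- Structure check: target, triketo acid and resorcylic acid are mutually consistent as (2R,3R)-trans compounds with the side chain on C7. The one descriptor that needs correcting is that of the 3-carboxylate A3 in alternative 2, which is (2R,3S) by the CIP rules (CO2Et outranks C2) although its arrangement in space is the same trans one.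
- Design changes (disconnection unchanged): the ring A phenol is carried as a methoxymethyl ether, not as an aryl silyl ether, because phenoxide or carbonate (step 5, step 12) can cleave a phenolic silyl ether and so expose a para-hydroxybenzyl ether to quinone methide chemistry. The acyl donor for chain extension is an N-methoxy-N-methyl amide instead of a cinnamate ester. (E)-Sinapic acid replaces an aldehyde-plus-olefination start and saves one step.
- Assumption: (E)-sinapic acid, 3,4-dihydroxybenzaldehyde, acetylacetone and all reagents named are taken as commercial.

## Structural features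

The target is a stilbenolignan. A syringyl ring (ring A) sits on C2 of a 2,3-dihydro-1,4-benzodioxine (dioxane ring B fused to benzo ring C). C3 carries CH2OH, and C7 of ring C is joined through an E-ethene bridge to C1 of a 3,5-dihydroxyphenyl ring (ring D). The only stereocentres are the adjacent ether carbons C2 and C3 of ring B, both R and trans; C2 is also benzylic to ring A. With the 4-hydroxyl of ring A free, the C2–O1 bond is a para-hydroxybenzyl aryl ether and can ionise to a quinone methide under acid or strong base. The electron-rich stilbene is sensitive to light, oxidants and strong acid. The real difficulty lies in ring B: which catechol oxygen goes to C2 and which to C3, and the absolute and relative configuration of two contiguous C–O centres, one of them prone to SN1 behaviour. The key step exploits ring D instead: oxygen on alternate carbons (C3', C5') and a carbon substituent on C1' mark it as a folded tetraketide. Its six carbons map onto C2–C7 of a 3,5,7-trioxo acid whose C8=C9 is already the stilbene alkene, and the ring closes by forming the C2–C7 bond. Ring D has no stereocentre and the alkene is carried in, so the key step makes chemoselectivity demands only.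

## Logic of the disconnections

**18 from 17.** Cut: the aryl O–C bond of the methoxymethyl acetal on ring A and the O–Si bond on the C3 side chain. Reason: the ring A phenol must stay masked to the end, since as a free para-hydroxybenzyl ether C2 would be exposed to quinone methide formation in every basic step, and the primary hydroxyl must not consume base. Gain: none in skeleton; 17 holds the whole carbon framework. Demand: one acid treatment mild enough for the benzylic ether and the stilbene.

**17 from 16.** Cut (in the synthetic direction): the bond from ring D to the carboxyl carbon. Reason: the carboxyl is the residue of the chain terminus that made ring closure possible and has no place in 18. Gain: 16, an ortho-carboxylated resorcinol, is recognised as the true product of ring construction. Demand: protodecarboxylation without acid or base strong enough to touch the protecting groups.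

**16 from 14 (key disconnection).** Cut: the ring D bond between the carboxyl-bearing carbon and the alkene-bearing carbon, C2–C7 of the chain. The two ring hydroxyls become the C3 and C5 carbonyls and the alkene-bearing ring carbon becomes the C7 carbonyl. Reason: every second carbon of ring D is oxygenated, so unfolding gives a linear poly-β-carbonyl chain. Gain: an aromatic ring is replaced by an unbranched chain without stereocentres. Demand: aldol closure at C7 must win over acyl transfer, closure through oxygen and conjugate addition, under conditions that spare ring B; 14 must react as the free acid.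

**14 from 13.** Cut: C1–C2, the carboxyl carbon. Reason: the β-keto acid is too labile to carry, and a one-carbon electrophile can be added last to the only carbon of 13 still deprotonable once both methylenes are ionised. Gain: 13 is a stable triketone. Demand: complete trianion formation and cold, quick handling of the product.

**13 from 11 and 12.** Cut: C6–C7, between the enone carbonyl and its α-methylene. Reason: this divides the chain into an unsaturated acyl donor and a symmetrical five-carbon diketone. Gain: 12 supplies five of the nine chain carbons in one operation. Demand: attack at the carbonyl carbon and not at the β-carbon, and no loss of nucleophile by proton transfer to the product; hence the N-methoxy-N-methyl amide in 11.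

**11 from 10.** Cut: the C8=C9 double bond. Reason: olefination of an aryl aldehyde with a stabilised phosphonate is the most reliable source of an E-alkene. Gain: the polyketide chain is detached from the heterocycle; 10 holds both stereocentres and little else that is sensitive. Demand: E selectivity, which is then carried unchanged into 18.

**10 from 9 (and 9 from 8 from 7).** Cut: O4–C3; in the two preceding operations the allyl O–C bond on O4 and the O–Si bond on the primary oxygen. Reason: O4, para to the formyl group, is the more acidic phenol and suits a redox-condensation etherification. Cutting here leaves the more easily ionised benzylic C2–O1 bond to be made earlier by epoxide opening. Gain: ring B opens to an acyclic aryl ether with one free secondary carbinol. Demand: clean inversion at that carbinol, which requires the primary hydroxyl blocked and O4 free.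

**7 from 4 and 6.** Cut: O1–C2. Reason: this bond is benzylic, the natural site for nucleophilic opening of an aryl epoxide. Gain: two aromatic building blocks of similar size, with both stereocentres held in one trans-epoxide. Demand: attack at the benzylic carbon only, with inversion and without ionisation, and by O1 only; O4 is therefore blocked as the allyl ether in 6.

**4 from 3.** Cut: both C–O bonds of the oxirane. Reason: an E-allylic alcohol is the standard substrate for reagent-controlled asymmetric epoxidation, which sets both centres at once. Gain: all stereochemistry is traced to an achiral alkene. Demand: the facial choice that gives the (2S,3S)-epoxide (two later inversions turn it into 2R,3R), and survival of an electron-rich benzylic epoxide.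

**3 from 2 from 1; 6 from 5.** Cut: the O–C bonds of two methoxymethyl groups and, in the branch, the allyl O–C bond; the acid is adjusted to the alcohol oxidation level. Reason: 1 already holds ring A, the E-alkene and the three-carbon chain; 5 already holds ring C with both oxygens and the formyl carbon that becomes C9. Gain: commercial materials. Demand: selective alkylation of the hydroxyl para to the formyl group in 5.

## Other disconnections considered

**Alternative 1:** The cut is the O1–C2 bond of ring B. Forward, acid would ionise the benzylic carbinol of the aryl glycerol ether A2 (either epimer at that carbon, ring A phenol free) to a para-quinone methide. The neighbouring phenol O1 would add to C2 and close the dioxane as the trans isomer A1, whose bromine on C7 is the handle for a later coupling that brings in ring D ready-made.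
- In its favour: the closure is stereoconvergent, so only C3 must be made enantiopure; it needs the ring A phenol free, so no protecting group is spent there; the preference for the diequatorial trans ring works for the plan.
- Against it here: the trans preference is an equilibrium position, not a stereospecific outcome. The quinone methide can also shed the CH2OH carbon as formaldehyde or be captured intermolecularly. The C3 centre must still be made with the correct etherification regiochemistry on a 4-bromocatechol. The product must then survive a palladium coupling with free phenols present.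
- Structure: A1 needs one controlled centre where the chosen plan needs two clean inversions (steps 5 and 8). Here the alternative is the better design, because it turns the cation-stabilising power of ring A, a threat to SN2 fidelity in step 5, into the driving force.
- Mechanism: the chosen route is kinetically stereospecific, the alternative thermodynamically controlled; neither is clearly safer.
- Step economy: the alternative is better. With ring D attached by coupling it should need roughly half the steps of the chosen plan, which spends steps 9 to 13 on building that ring.

**Alternative 2:** The cut removes C3 of ring B, that is the O4–C3 and C2–C3 bonds. Forward, a copper carbene made from the diazo ester A5 with a chiral bis(oxazoline) complex of CuOTf (monovalent copper) would attack the acetal oxygen of the 2-aryl-1,3-benzodioxole A4 that lies para to the silyloxy group. A 1,2-shift of the benzylic acetal carbon from oxygen to the ylide carbon would then expand the acetal to the dioxane ester A3.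
- In its favour: A4 is a simple acetal of a catechol and an aryl aldehyde, so ring B is reached in very few steps with two bonds made at once. The ester centre of A3 is epimerisable, so a cis/trans mixture could be drained to trans with base. Ester reduction gives the CH2OH group.
- Against it here: the acetal carbon of A4 is racemic and its configuration is not kept through a stepwise shift, so relative and absolute configuration must both be imposed by the catalyst. The choice between the two acetal oxygens rests on a modest electronic bias. Carbenes also attack electron-rich arenes and dimerise. C7 arrives as an oxygen, which must be turned into a sulfonate and cross-coupled before the alkene can be attached.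
- Structure: the chosen plan brings the C7 carbon and both stereocentres from an established asymmetric epoxidation; A3 needs later changes at C7, at the C3 substituent and on ring A.
- Mechanism: two stereospecific SN2 reactions against a catalyst-controlled ylide rearrangement; the chosen plan is on firmer ground for absolute configuration.
- Step economy: for ring B itself the alternative is better (two operations against steps 1 to 8). The later functional-group changes cancel part of this, so overall it is about equal, or shorter if ring D is brought in by coupling.

**Alternative 3:** The cut is the O4–C3 bond, the same bond that step 8 of the chosen plan forms. Forward, the phenoxide O4 of the aryloxy-epoxide A7 would attack the internal epoxide carbon from the rear, closing ring B in the 6-exo mode with inversion and releasing the CH2OH group in A6.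
- In its favour: strain release replaces phosphine and azodicarboxylate activation; there is no elimination pathway; the closure is the one known from simple glycidyl aryl ethers; CH2OH needs no protection before closure.
- Against it here: the unhindered terminal carbon offers a competing 7-endo opening to a benzodioxepinol, while the internal carbon is flanked by the fully substituted C2. Making A7 needs selective activation of the primary hydroxyl and epoxide formation while O4 is still masked. The freed CH2OH must be protected before any strong-base chemistry.
- Structure: the stereochemical logic (asymmetric epoxidation, two inversions) is the same as in the chosen plan; equal.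
- Mechanism: both closures are intramolecular SN2 reactions. The epoxide version is more atom-economical and is kept as the fallback for step 8, but its regiochemical question has no counterpart in the Mitsunobu closure; about equal.
- Step economy: for the dioxane alone, equal (three operations from 7 either way). As a whole plan, in which A6 is olefinated with a phosphonate that carries ring D, it should be about four steps shorter than the chosen route, and on this count it is the better plan.

Key step: step 12

## Route

Step 1
Reactants: 1 (E)-sinapic acid, (2E)-3-(4-hydroxy-3,5-dimethoxyphenyl)prop-2-enoic acid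
Product: 2 methoxymethyl (2E)-3-ArM-prop-2-enoate
Conditions: MOMCl (2.5 equiv), i-Pr2NEt (3 equiv), CH2Cl2, 0 °C to rt
Reagents that add atoms: chloromethyl methyl ether, COCCl
Why: O-Alkylation of both the phenoxide and the carboxylate by the reactive chloromethyl ether under amine base. The acetal ether is inert to every base used later, and the acetal ester is simply a reducible ester.

Step 2
Reactants: 2 methoxymethyl (2E)-3-ArM-prop-2-enoate
Product: 3 (2E)-3-ArM-prop-2-en-1-ol
Conditions: i-Bu2AlH (3.5 equiv), CH2Cl2, −78 to −20 °C; aq. KNaC4H4O6 work-up
Reagents that add atoms: none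
Why: 1,2-Reduction of a conjugated ester by i-Bu2AlH gives the allylic alcohol without touching the alkene or the aryl acetal; the E geometry is retained.

Step 3
Reactants: 3 (2E)-3-ArM-prop-2-en-1-ol
Product: 4 [(2S,3S)-3-ArM-oxiran-2-yl]methanol (trans)
Conditions: Ti(Oi-Pr)4 (10 mol %), L-(+)-diethyl tartrate (14 mol %), t-BuOOH (2 equiv, decane solution), 4 Å molecular sieves, CH2Cl2, −25 °C
Reagents that add atoms: tert-butyl hydroperoxide, CC(C)(C)OO
Why: Sharpless asymmetric epoxidation of an E-allylic alcohol; with the (R,R)-tartrate the titanium-bound peroxide is delivered to the face that gives the (2S,3S)-trans-epoxide, as with E-cinnamyl alcohols in general. Both stereocentres of the target are set here (each is inverted once, in steps 5 and 8). The catalytic protocol with sieves at low temperature limits opening of the electron-rich benzylic epoxide.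

Step 4
Reactants: 5 3,4-dihydroxybenzaldehyde
Product: 6 3-hydroxy-4-(prop-2-en-1-yloxy)benzaldehyde
Conditions: allyl bromide (1.05 equiv), NaHCO3 (1.5 equiv), NaI (0.1 equiv), DMF, 40 °C
Reagents that add atoms: allyl bromide, C=CCBr
Why: Phenol O-alkylation; the hydroxyl para to the formyl group is clearly the more acidic, so the weak base ionises and alkylates it selectively. O4 is blocked and O1 left free.

Step 5
Reactants: 4 [(2S,3S)-3-ArM-oxiran-2-yl]methanol; 6 3-hydroxy-4-(prop-2-en-1-yloxy)benzaldehyde
Product: 7 3-[(1R,2S)-1-ArM-2,3-dihydroxypropoxy]-4-(prop-2-en-1-yloxy)benzaldehyde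
Conditions: 6 (1.3 equiv), Cs2CO3 (0.3 equiv), DMF, 70 °C
Reagents that add atoms: none
Why: Stereospecific SN2 opening of a trans-3-aryl-2,3-epoxy alcohol by a phenoxide under weakly basic conditions free of Lewis acid. Attack goes to the benzylic carbon (activated by ring A, while the other epoxide carbon is deactivated by the adjacent CH2OH) and inverts it, so 3S in 4 becomes the R-configured future C2. Only O1 can react because O4 is an allyl ether, and catalytic base suffices because the alkoxide formed is reprotonated by the phenol.

Step 6
Reactants: 7 3-[(1R,2S)-1-ArM-2,3-dihydroxypropoxy]-4-(prop-2-en-1-yloxy)benzaldehyde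
Product: 8 3-{(1R,2S)-3-[(tert-butyldimethylsilyl)oxy]-1-ArM-2-hydroxypropoxy}-4-(prop-2-en-1-yloxy)benzaldehyde
Conditions: TBSCl (1.1 equiv), imidazole (2 equiv), CH2Cl2, 0 °C
Reagents that add atoms: tert-butyldimethylsilyl chloride, CC(C)(C)[Si](C)(C)Cl
Why: Silylation with a bulky chlorosilane distinguishes the primary from the hindered secondary hydroxyl. The secondary carbinol stays free as the site of ring closure.

Step 7
Reactants: 8 3-{(1R,2S)-3-[(tert-butyldimethylsilyl)oxy]-1-ArM-2-hydroxypropoxy}-4-(prop-2-en-1-yloxy)benzaldehyde
Product: 9 3-{(1R,2S)-3-[(tert-butyldimethylsilyl)oxy]-1-ArM-2-hydroxypropoxy}-4-hydroxybenzaldehyde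
Conditions: Pd(PPh3)4 (5 mol %), morpholine (5 equiv), THF, rt
Reagents that add atoms: none
Why: Tsuji–Trost deallylation: zerovalent palladium ionises the allyl aryl ether (the phenoxide para to the formyl group is a good leaving group) and morpholine traps the allyl fragment. Silyl ether, acetal and aldehyde are not affected.

Step 8
Reactants: 9 3-{(1R,2S)-3-[(tert-butyldimethylsilyl)oxy]-1-ArM-2-hydroxypropoxy}-4-hydroxybenzaldehyde
Product: 10 (2R,3R)-3-{[(tert-butyldimethylsilyl)oxy]methyl}-2-ArM-2,3-dihydro-1,4-benzodioxine-7-carbaldehyde (trans)
Conditions: PPh3 (1.5 equiv), DIAD (1.5 equiv), THF (0.01 M), 0 °C to rt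
Reagents that add atoms: none
Why: Intramolecular Mitsunobu etherification (6-exo-tet): the phenol para to the formyl group is acidic enough to protonate the betaine, and its phenoxide displaces the oxyphosphonium group from the rear. The S carbinol of 9 thus becomes the R-configured C3, with the CH2O substituent trans to the aryl group on C2. High dilution disfavours intermolecular etherification.

Step 9
Reactants: 10 (2R,3R)-3-{[(tert-butyldimethylsilyl)oxy]methyl}-2-ArM-2,3-dihydro-1,4-benzodioxine-7-carbaldehyde
Product: 11 (2E)-3-BD-N-methoxy-N-methylprop-2-enamide
Conditions: (EtO)2P(O)CH2C(O)N(OMe)Me (1.3 equiv), NaH (1.3 equiv), THF, 0 °C to rt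
Reagents that add atoms: diethyl [2-(methoxy(methyl)amino)-2-oxoethyl]phosphonate, CCOP(=O)(CC(=O)N(C)OC)OCC
Why: Horner–Wadsworth–Emmons olefination with a stabilised amide phosphonate gives the E-alkene under thermodynamic control. It installs the future stilbene double bond and the acyl donor in one step; the ether stereocentres carry no acidic hydrogen.

Step 10
Reactants: 11 (2E)-3-BD-N-methoxy-N-methylprop-2-enamide; 12 acetylacetone (pentane-2,4-dione)
Product: 13 (7E)-8-BD-oct-7-ene-2,4,6-trione
Conditions: 12 (2.0 equiv), LiN(i-Pr)2 (4.1 equiv), THF, −78 to 0 °C; then 11, −78 to −20 °C; cold dilute HCl to pH 5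
Reagents that add atoms: none
Why: C-Acylation of a β-diketone dianion at its terminal, more basic carbon. The N-methoxy-N-methyl amide is attacked at the carbonyl carbon and not at the β-carbon, and its chelated tetrahedral adduct persists until work-up, so the more acidic triketone never meets the dianion.

Step 11
Reactants: 13 (7E)-8-BD-oct-7-ene-2,4,6-trione
Product: 14 (8E)-9-BD-3,5,7-trioxonon-8-enoic acid
Conditions: LiN(i-Pr)2 (3.5 equiv), THF, −78 to 0 °C; CO2 (gas), −78 °C; cold dilute HCl to pH 3, cold extraction, used at once
Reagents that add atoms: carbon dioxide, O=C=O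
Why: Polyanion carboxylation of a 1,3,5-triketone: after both methylenes are ionised, the third equivalent of base deprotonates the terminal methyl, the only site left, and this most reactive carbanion takes up CO2. Cold acidification frees the β-keto acid, which is not stored because it loses CO2 on standing.

Step 12
Reactants: 14 (8E)-9-BD-3,5,7-trioxonon-8-enoic acid
Product: 16 2,4-dihydroxy-6-[(E)-2-BD-ethenyl]benzoic acid, via cyclic aldol adduct 15 (not isolated)
Conditions: aq. NaHCO3/Na2CO3 buffer (pH about 9)–THF, 20 °C, argon, dark; then cold dilute HCl to pH 3
Reagents that add atoms: none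
Why: In the mildly basic aqueous medium the acid is present as its carboxylate and the diketone units as enol(ate)s; the enol(ate) carbon C2, between the carboxylate and the C3 carbonyl, adds to the C7 carbonyl to give the cyclic β-hydroxy ketone 15, which loses water twice, the second loss being driven by aromatisation, to give the 2,4-dihydroxybenzoate. The closest known reaction type is the base-induced cyclodehydration of β,δ,ζ-triketo carboxylic acids to 6-substituted 2,4-dihydroxybenzoic acids, the laboratory counterpart of stilbene synthase chemistry. The one ring formed (ring D) closes in the 6-(enolendo)-exo-trig mode with one new C–C bond, C2–C7. No stereocentre is created in the product: the two sp3 centres of 15 vanish on aromatisation, the E-alkene comes unchanged from step 9, and the ether centres C2 and C3 of ring B are neither acidic nor electrophilic here. The selectivity needed is aldol closure at C7 over acyl transfer, closure through oxygen and conjugate addition: a carboxylate is not an acylating agent, which rules out the phloroglucinol pathway; the absence of strong acid rules out dehydrative closure to a 4-pyranone; and addition of C4 or of an enol oxygen to C9 is reversible whereas aromatisation is not, so 16 is the thermodynamic sink.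

Step 13
Reactants: 16 2,4-dihydroxy-6-[(E)-2-BD-ethenyl]benzoic acid
Product: 17 5-[(E)-2-BD-ethenyl]benzene-1,3-diol
Conditions: DMF, 120 °C, argon, dark
Reagents that add atoms: none
Why: Thermal protodecarboxylation of a 2,4-dihydroxybenzoic acid: the ring carbon bearing the carboxyl is ortho and para to the two hydroxyls, is protonated at the ipso position and then loses CO2. The neutral conditions leave the acetal, the silyl ether and the E-alkene alone.

Step 14
Reactants: 17 5-[(E)-2-BD-ethenyl]benzene-1,3-diol
Product: 18 5-{(E)-2-[(2R,3R)-2-(4-hydroxy-3,5-dimethoxyphenyl)-3-(hydroxymethyl)-2,3-dihydro-1,4-benzodioxin-7-yl]ethenyl}benzene-1,3-diol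
Conditions: HCl (1.25 M in MeOH, 5 equiv), THF–MeOH, 40 °C, argon, dark
Reagents that add atoms: none
Why: Acid-catalysed transacetalisation removes the aryl methoxymethyl ether and methanolysis removes the primary silyl ether in the same operation. The trans-diequatorial dioxane is the preferred isomer and C3 is not involved, so even a reversible ionisation at C2 should return the same compound.

## Compound list

1 | (E)-sinapic acid, (2E)-3-(4-hydroxy-3,5-dimethoxyphenyl)prop-2-enoic acid | COc1cc(/C=C/C(=O)O)cc(OC)c1O | starting material
2 | methoxymethyl (2E)-3-[3,5-dimethoxy-4-(methoxymethoxy)phenyl]prop-2-enoate | COCOC(=O)/C=C/c1cc(OC)c(OCOC)c(OC)c1 | intermediate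
3 | (2E)-3-[3,5-dimethoxy-4-(methoxymethoxy)phenyl]prop-2-en-1-ol | OC/C=C/c1cc(OC)c(OCOC)c(OC)c1 | intermediate
4 | [(2S,3S)-3-[3,5-dimethoxy-4-(methoxymethoxy)phenyl]oxiran-2-yl]methanol (trans) | OC[C@@H]1O[C@H]1c1cc(OC)c(OCOC)c(OC)c1 | intermediate
5 | 3,4-dihydroxybenzaldehyde | O=Cc1ccc(O)c(O)c1 | starting material
6 | 3-hydroxy-4-(prop-2-en-1-yloxy)benzaldehyde | C=CCOc1ccc(C=O)cc1O | intermediate
7 | 3-{(1R,2S)-1-[3,5-dimethoxy-4-(methoxymethoxy)phenyl]-2,3-dihydroxypropoxy}-4-(prop-2-en-1-yloxy)benzaldehyde | OC[C@H](O)[C@H](Oc1cc(C=O)ccc1OCC=C)c1cc(OC)c(OCOC)c(OC)c1 | intermediate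
8 | 3-{(1R,2S)-3-[(tert-butyldimethylsilyl)oxy]-1-[3,5-dimethoxy-4-(methoxymethoxy)phenyl]-2-hydroxypropoxy}-4-(prop-2-en-1-yloxy)benzaldehyde | CC(C)(C)[Si](C)(C)OC[C@H](O)[C@H](Oc1cc(C=O)ccc1OCC=C)c1cc(OC)c(OCOC)c(OC)c1 | intermediate
9 | 3-{(1R,2S)-3-[(tert-butyldimethylsilyl)oxy]-1-[3,5-dimethoxy-4-(methoxymethoxy)phenyl]-2-hydroxypropoxy}-4-hydroxybenzaldehyde | CC(C)(C)[Si](C)(C)OC[C@H](O)[C@H](Oc1cc(C=O)ccc1O)c1cc(OC)c(OCOC)c(OC)c1 | intermediate
10 | (2R,3R)-3-{[(tert-butyldimethylsilyl)oxy]methyl}-2-[3,5-dimethoxy-4-(methoxymethoxy)phenyl]-2,3-dihydro-1,4-benzodioxine-7-carbaldehyde (trans) | COCOc1c(OC)cc([C@H]2Oc3cc(C=O)ccc3O[C@@H]2CO[Si](C)(C)C(C)(C)C)cc1OC | intermediate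
11 | (2E)-3-[(2R,3R)-3-{[(tert-butyldimethylsilyl)oxy]methyl}-2-[3,5-dimethoxy-4-(methoxymethoxy)phenyl]-2,3-dihydro-1,4-benzodioxin-7-yl]-N-methoxy-N-methylprop-2-enamide | COCOc1c(OC)cc([C@H]2Oc3cc(/C=C/C(=O)N(C)OC)ccc3O[C@@H]2CO[Si](C)(C)C(C)(C)C)cc1OC | intermediate
12 | acetylacetone (pentane-2,4-dione) | CC(=O)CC(C)=O | starting material
13 | (7E)-8-[(2R,3R)-3-{[(tert-butyldimethylsilyl)oxy]methyl}-2-[3,5-dimethoxy-4-(methoxymethoxy)phenyl]-2,3-dihydro-1,4-benzodioxin-7-yl]oct-7-ene-2,4,6-trione | COCOc1c(OC)cc([C@H]2Oc3cc(/C=C/C(=O)CC(=O)CC(C)=O)ccc3O[C@@H]2CO[Si](C)(C)C(C)(C)C)cc1OC | intermediate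
14 | (8E)-9-[(2R,3R)-3-{[(tert-butyldimethylsilyl)oxy]methyl}-2-[3,5-dimethoxy-4-(methoxymethoxy)phenyl]-2,3-dihydro-1,4-benzodioxin-7-yl]-3,5,7-trioxonon-8-enoic acid | COCOc1c(OC)cc([C@H]2Oc3cc(/C=C/C(=O)CC(=O)CC(=O)CC(=O)O)ccc3O[C@@H]2CO[Si](C)(C)C(C)(C)C)cc1OC | intermediate
15 | 2-[(E)-2-BD-ethenyl]-2-hydroxy-4,6-dioxocyclohexane-1-carboxylic acid (cyclic aldol adduct, mixture of diastereomers at the two new ring carbons, BD as defined in the remarks) | COCOc1c(OC)cc([C@H]2Oc3cc(/C=C/C4(O)CC(=O)CC(=O)C4C(=O)O)ccc3O[C@@H]2CO[Si](C)(C)C(C)(C)C)cc1OC | intermediate (not isolated)
16 | 2-[(E)-2-[(2R,3R)-3-{[(tert-butyldimethylsilyl)oxy]methyl}-2-[3,5-dimethoxy-4-(methoxymethoxy)phenyl]-2,3-dihydro-1,4-benzodioxin-7-yl]ethenyl]-4,6-dihydroxybenzoic acid | COCOc1c(OC)cc([C@H]2Oc3cc(/C=C/c4cc(O)cc(O)c4C(=O)O)ccc3O[C@@H]2CO[Si](C)(C)C(C)(C)C)cc1OC | intermediate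
17 | 5-[(E)-2-[(2R,3R)-3-{[(tert-butyldimethylsilyl)oxy]methyl}-2-[3,5-dimethoxy-4-(methoxymethoxy)phenyl]-2,3-dihydro-1,4-benzodioxin-7-yl]ethenyl]benzene-1,3-diol | COCOc1c(OC)cc([C@H]2Oc3cc(/C=C/c4cc(O)cc(O)c4)ccc3O[C@@H]2CO[Si](C)(C)C(C)(C)C)cc1OC | intermediate
18 | 5-[(E)-2-[(2R,3R)-2-(4-hydroxy-3,5-dimethoxyphenyl)-3-(hydroxymethyl)-2,3-dihydro-1,4-benzodioxin-7-yl]ethenyl]benzene-1,3-diol | COc1cc([C@H]2Oc3cc(/C=C/c4cc(O)cc(O)c4)ccc3O[C@@H]2CO)cc(OC)c1O | target

## Step count and least certain steps

Total step count: 14. Longest linear sequence: 13 steps (steps 1 to 3 and 5 to 14, from 1); step 4 is a one-step branch.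

**Step 12 (key step).** The most likely failure is loss of CO2 from the β-keto acid terminus before ring closure, which returns 13. The second is closure through oxygen (oxa-conjugate addition to C9, or pyranone formation if the medium turns acidic), because the enone carbonyl C7 is a weaker electrophile than a saturated ketone. Fallback, setting out from 10 and returning at 18: ring D is brought in ready-made. Aldehyde 10 would be olefinated (NaH, THF, 0 °C) with the known diethyl [3,5-bis(methoxymethoxy)benzyl]phosphonate to the fully protected stilbene F1. Methanolic HCl as in step 14 would then remove the three acetal groups and the silyl group to give 18. This gives up the ring construction and bypasses steps 9 to 13.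

**Step 11.** Likely failures are incomplete trianion formation, carboxylation on oxygen, decarboxylation of 14 during acidification and extraction, and, with excess amide base, deprotonation at C2 of ring B followed by β-elimination of the O4 aryloxide. Fallback, setting out from 11 and returning at 16: the carboxyl carbon is brought in already masked. Amide 11 would acylate the dilithium dianion (LiN(i-Pr)2, THF, −78 °C) of the known 2,2-dimethyl-6-(2-oxopropyl)-4H-1,3-dioxin-4-one to give the diketo-dioxinone F2, in which the β-keto acid is locked as an enol acetonide that can neither lose CO2 nor transfer its acyl group. Et3N in CH2Cl2 should effect the same C2–C7 aldol closure and aromatisation to the benzodioxinone F3, and aqueous KOH in THF would open the acetonide to 16.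

**Step 3.** The likely failure is opening of the new epoxide at its benzylic carbon by isopropanol or tert-butanol under titanium Lewis acid activation, since ring A stabilises positive charge there; enantiomeric purity would also suffer if the catalyst is partly deactivated. Fallback, setting out from 3 and returning at 8: alcohol 3 would be silylated (TBSCl, imidazole) to the silyl ether F4. F4 would be epoxidised without any Lewis acid by the dioxirane formed from KHSO5 (as 2KHSO5·KHSO4·K2SO4) and the L-configured enantiomer of the fructose-derived Shi ketone (from L-sorbose) in K2CO3-buffered aqueous acetonitrile at pH about 10.5; by the spiro transition-state model this enantiomer attacks the face that leads to the (2S,3S)-epoxy silyl ether F5. Opening of F5 with 6 under the conditions of step 5 leads directly to 8.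

**Step 8.** The likely failure is β-elimination of the activated secondary alcohol, or intermolecular etherification, because the carbinol lies between two branched carbons. Fallback, setting out from 7 and returning at 10: the electrophile is changed to an epoxide. Diol 7 would be sulfonylated at the primary hydroxyl (TsCl, Et3N, Bu2SnO cat.) to the primary tosylate F6 and closed with K2CO3 in MeOH to the terminal epoxide F7, with the carbinol configuration retained. Pd(PPh3)4 and K2CO3 in MeOH would then remove the allyl group, and the phenoxide so formed would open the epoxide at its internal carbon (6-exo, inversion) to the free alcohol F8, the same compound as A6. Silylation (TBSCl, imidazole) gives 10. The new risk is competing attack at the terminal epoxide carbon.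

## Further compounds

F1 | step 12 | (2R,3R)-7-{(E)-2-[3,5-bis(methoxymethoxy)phenyl]ethenyl}-3-{[(tert-butyldimethylsilyl)oxy]methyl}-2-[3,5-dimethoxy-4-(methoxymethoxy)phenyl]-2,3-dihydro-1,4-benzodioxine | COCOc1c(OC)cc([C@H]2Oc3cc(/C=C/c4cc(OCOC)cc(OCOC)c4)ccc3O[C@@H]2CO[Si](C)(C)C(C)(C)C)cc1OC
F2 | step 11 | 6-[(5E)-6-BD-2,4-dioxohex-5-en-1-yl]-2,2-dimethyl-4H-1,3-dioxin-4-one | COCOc1c(OC)cc([C@H]2Oc3cc(/C=C/C(=O)CC(=O)CC4=CC(=O)OC(C)(C)O4)ccc3O[C@@H]2CO[Si](C)(C)C(C)(C)C)cc1OC
F3 | step 11 | 5-[(E)-2-BD-ethenyl]-7-hydroxy-2,2-dimethyl-4H-1,3-benzodioxin-4-one | COCOc1c(OC)cc([C@H]2Oc3cc(/C=C/c4cc(O)cc5OC(C)(C)OC(=O)c45)ccc3O[C@@H]2CO[Si](C)(C)C(C)(C)C)cc1OC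
F4 | step 3 | tert-butyl{[(2E)-3-[3,5-dimethoxy-4-(methoxymethoxy)phenyl]prop-2-en-1-yl]oxy}dimethylsilane | COCOc1c(OC)cc(/C=C/CO[Si](C)(C)C(C)(C)C)cc1OC
F5 | step 3 | tert-butyl{[(2S,3S)-3-[3,5-dimethoxy-4-(methoxymethoxy)phenyl]oxiran-2-yl]methoxy}dimethylsilane | CC(C)(C)[Si](C)(C)OC[C@@H]1O[C@H]1c1cc(OC)c(OCOC)c(OC)c1
F6 | step 8 | (2S,3R)-3-[3,5-dimethoxy-4-(methoxymethoxy)phenyl]-3-[5-formyl-2-(prop-2-en-1-yloxy)phenoxy]-2-hydroxypropyl 4-methylbenzenesulfonate | Cc1ccc(S(=O)(=O)OC[C@H](O)[C@H](Oc2cc(C=O)ccc2OCC=C)c3cc(OC)c(OCOC)c(OC)c3)cc1
F7 | step 8 | 3-{(R)-[3,5-dimethoxy-4-(methoxymethoxy)phenyl][(2S)-oxiran-2-yl]methoxy}-4-(prop-2-en-1-yloxy)benzaldehyde | C=CCOc1ccc(C=O)cc1O[C@@H]([C@@H]2CO2)c3cc(OC)c(OCOC)c(OC)c3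
F8 | step 8 | (2R,3R)-2-[3,5-dimethoxy-4-(methoxymethoxy)phenyl]-3-(hydroxymethyl)-2,3-dihydro-1,4-benzodioxine-7-carbaldehyde | COCOc1c(OC)cc([C@H]2Oc3cc(C=O)ccc3O[C@@H]2CO)cc1OC
A1 | alternative 1 | [(2R,3R)-7-bromo-2-(4-hydroxy-3,5-dimethoxyphenyl)-2,3-dihydro-1,4-benzodioxin-3-yl]methanol | COc1cc([C@H]2Oc3cc(Br)ccc3O[C@@H]2CO)cc(OC)c1O
A2 | alternative 1 | (2R)-2-(4-bromo-2-hydroxyphenoxy)-1-(4-hydroxy-3,5-dimethoxyphenyl)propane-1,3-diol (either epimer at C1) | COc1cc(C(O)[C@@H](CO)Oc2ccc(Br)cc2O)cc(OC)c1O
A3 | alternative 2 | ethyl (2R,3S)-2-[4-(2,2-dimethylpropanoyloxy)-3,5-dimethoxyphenyl]-7-[(triisopropylsilyl)oxy]-2,3-dihydro-1,4-benzodioxine-3-carboxylate (trans) | COc1cc([C@H]2Oc3cc(O[Si](C(C)C)(C(C)C)C(C)C)ccc3O[C@@H]2C(=O)OCC)cc(OC)c1OC(=O)C(C)(C)C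
A4 | alternative 2 | 2,6-dimethoxy-4-{5-[(triisopropylsilyl)oxy]-1,3-benzodioxol-2-yl}phenyl 2,2-dimethylpropanoate (racemic at the acetal carbon) | COc1cc(C2Oc3ccc(O[Si](C(C)C)(C(C)C)C(C)C)cc3O2)cc(OC)c1OC(=O)C(C)(C)C
A5 | alternative 2 | ethyl diazoacetate | CCOC(=O)C=[N+]=[N-]
A6 | alternative 3 | (2R,3R)-2-[3,5-dimethoxy-4-(methoxymethoxy)phenyl]-3-(hydroxymethyl)-2,3-dihydro-1,4-benzodioxine-7-carbaldehyde | COCOc1c(OC)cc([C@H]2Oc3cc(C=O)ccc3O[C@@H]2CO)cc1OC
A7 | alternative 3 | 3-{(R)-[3,5-dimethoxy-4-(methoxymethoxy)phenyl][(2S)-oxiran-2-yl]methoxy}-4-hydroxybenzaldehyde | O=Cc1ccc(O)c(O[C@@H]([C@@H]2CO2)c3cc(OC)c(OCOC)c(OC)c3)c1
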